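**One step.** In a one-step world, with [partner] held near 0.500 M (the pseudo-first-order picture), target climbs a single exponential and a flask has two times: its stay, 15 h, and the fill time, which is how long target would take to reach the whole charge at its opening rate. Target is then one minus the exponential of minus their ratio.

| setting | dawn | summer | Saturday's | Friday's | Monday's | Sunday's |
|---|---|---|---|---|---|---|
| starting material | 0.20 M | 0.20 M | 0.20 M | 0.20 M | 0.20 M | 0.20 M |
| partner | 0.50 M | 0.50 M | 0.500 M | 0.500 M | 0.500 M | 0.500 M |
| second substrate | 0.020 M | 0.080 M | 0.0400 M | 0.0400 M | 0.0400 M | 0.0400 M |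
| temperature | −6 °C | 35 °C | 0 °C | −25 °C | 50 °C | 25 °C |
| remark | run made earlier | run made earlier |  |  |  |  |
| time |  |  | 15 h | 15 h | 15 h | 15 h |

| run | time / h | target / % | starting material / % |
|---|---|---|---|
| dawn | 1.50 | 0 | 99.3 |
| dawn | 5.00 | 0 | 101.0 |
| dawn | 8.00 | 0.8 | 98.9 |
| dawn | 12.0 | 0 | 99.3 |
| dawn | 20.0 | 0 | 100.0 |
| summer | 0.250 | 0.6 | 98.4 |
| summer | 0.833 | 5.0 | 94.9 |
| summer | 1.33 | 7.3 | 92.7 |
| summer | 2.00 | 11.0 | 88.0 |
| summer | 4.00 | 17.2 | 81.2 |

(readings scatter by 1 percentage point)

- the numbers in the tables scatter with a standard deviation of 1 percentage point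
- steps under discussion: starting material + partner <-> target; second substrate + partner <-> second product; partner -> decomposed reagent; partner + target -> over-reaction product; second substrate <-> dormant form

1. the best flask by amount of target, in percent of the starting material charged; "all alike" if 1.5 percentage points covers them all (Saturday's / Friday's / Monday's / Sunday's / all alike)
2. amount of target at the end, in percent of the starting material charged, Saturday's
3. amount of target at the end, in percent of the starting material charged, Friday's
4. amount of target at the end, in percent of the starting material charged, Monday's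
5. amount of target at the end, in percent of the starting material charged, Sunday's

**The slope.** The summer run reads 11.0% at 2.00 h, which, taken as a chord over that stretch, gives an estimated fill time of 18.2 h. The dawn run shows no rise beyond the scatter of 1 percentage point in 20.0 h, so its fill time is at least 2000 h. Across those 41.0 K, the logarithm of the fill time falls by about 0.0498 K⁻¹ in decades; this estimate is the fill slope.

**Four flasks.** My reckoning gives fill times of 17700 h for Friday's, 1010 h for Saturday's and 57.2 h for Sunday's. These are estimates, and the one-step formula turns them into target of about 0.0847%, 1.47% and 23.1%. Sunday's has the shortest of the three. Monday's fill time, 3.26 h, is shorter than the stay, which takes that flask beyond the one-step picture. The summer run's second stretch already added 6.2 points against 11.0% in its first, so I give Monday's no number.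

**The forecast.** The forecast named Monday's best, with 35% there, 21% for Sunday's, 1.5% for Saturday's and 0% for Friday's, holding that “partner decay or reversibility caps it”.

**The flasks.** Sunday's gave the most, 19.4% of target, against 10.3% for Monday's, 1.09% for Saturday's and 0.0206% for Friday's.

    starting material + partner ⇌ target (K = 3.40 M⁻¹, k = 0.0414 M⁻¹ h⁻¹, Ea = 90.0 kJ mol⁻¹, ΔH = −8.00 kJ mol⁻¹)
    second substrate + partner ⇌ second product (K = 68.5 M⁻¹, k = 0.353 M⁻¹ h⁻¹, Ea = 77.0 kJ mol⁻¹, ΔH = −90.0 kJ mol⁻¹)
    partner → decomposed reagent (k = 0.00495 h⁻¹, Ea = 114 kJ mol⁻¹)
    partner + target → over-reaction product (k = 0.0342 M⁻¹ h⁻¹, Ea = 77.0 kJ mol⁻¹)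
    second substrate ⇌ dormant form (K = 1.93, k = 0.0513 h⁻¹, Ea = 103 kJ mol⁻¹, ΔH = −7.00 kJ mol⁻¹)
    (constants at 25 °C)

**Stay against fill.** In Friday's, the forward path alone gives starting material a half-life of 2100 d, a fill time of 72600 h, longer than the estimate of 17700 h from the fill slope. The stay of 15 h is 0.0207% of that fill time, and Friday's target stood at 0.0206%. In Sunday's, the same slope gave an estimated fill time of 57.2 h and a one-step target of 23.1%, and target stood at 19.4%. Monday's ended with partner at 7.17% of its charge and over-reaction product at 17.1%.

The numbers in the tables were generated by integration on assumed constants; the scatter is artificial.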